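**Plan**

1. Lactone numbering used in the text: O1, C2(=O), C3(OH), C4(aryl), C5(CO2Me)(CH2Ar); in the systematic ester names C5 is position 2, C4 position 3 and C3 position 4.
2. Retrosynthetic cuts in order: the O-benzyl and O-silyl groups; C4–aryl (cross-coupling); C3–C4 of the butenolide (Claisen/Dieckmann closure); C5–CH2Ar (enolate alkylation); the tartronate O–acyl bond; the O–C2 bond of the dihydrobenzofuran (epoxide opening); the aryl–prenyl bond.
3. Enabling feature: C5 carries CO2Me and, as ring carbon C4, a second carbon at the carboxyl oxidation level, so with C3–C4 opened it is the central carbon of a 2-acyloxy-2-arylmethylmalonate bearing two identical methyl esters.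
4. Forward order: the dihydrofuran ring is closed on the benzoate first, its benzylic bromide alkylates a preformed (benzyloxyacetoxy)malonate, the butenolide ring is closed by the ester-group-selective Dieckmann step, and the 4-hydroxyphenyl ring is attached last at C4 through the triflate.
5. Stereochemistry: the (S) center of the dihydrobenzofuran comes from a Shi epoxidation ((R)-epoxide) followed by SN2 inversion; (S) at C5 comes from a chiral lithium amide that selects one of the two methyl esters.

Key step: step 10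

Assumption: the sense in which the chiral amide selects between the two ester groups in step 10 cannot be derived from precedent; whichever commercial enantiomer of the amine hydrochloride delivers the (5S) epimer is used.

Step 1
Reactants: 1 methyl 4-hydroxybenzoate; 2 1-bromo-3-methylbut-2-ene (prenyl bromide)
Product: 3 methyl 4-hydroxy-3-(3-methylbut-2-en-1-yl)benzoate
Conditions: NaH (1.0 equiv), toluene, 0 °C to rt; then 2, rt
Reagents that add atoms: none
Why: Phenoxide ortho-C-alkylation: in toluene the sodium phenoxide reacts as a tight ion pair whose oxygen is shielded by the cation, so the allylic bromide should be taken up at the ortho carbon (both ortho positions are equivalent) and tautomerisation restores the phenol.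

Step 2
Reactants: 3 methyl 4-hydroxy-3-(3-methylbut-2-en-1-yl)benzoate
Product: 4 methyl 3-(3-methylbut-2-en-1-yl)-4-[(triisopropylsilyl)oxy]benzoate
Conditions: TIPSCl, imidazole, DMF, rt
Reagents that add atoms: chlorotriisopropylsilane (TIPSCl), SMILES CC(C)[Si](Cl)(C(C)C)C(C)C
Why: Silyl ether formation with imidazole as base and nucleophilic catalyst masks the acidic phenol, so that the dioxirane of step 3 meets no oxidisable phenoxide and the epoxide cannot cyclise prematurely in the basic buffer.

Step 3
Reactants: 4 methyl 3-(3-methylbut-2-en-1-yl)-4-[(triisopropylsilyl)oxy]benzoate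
Product: 5 methyl 3-{[(2R)-3,3-dimethyloxiran-2-yl]methyl}-4-[(triisopropylsilyl)oxy]benzoate
Conditions: D-fructose-derived Shi ketone (30 mol%), Oxone (2KHSO5·KHSO4·K2SO4), K2CO3, Bu4NHSO4, MeCN/CH2(OMe)2/aq. Na2B4O7 buffer, 0 °C
Reagents that add atoms: potassium peroxymonosulfate (active component of Oxone), SMILES [K+].[O-]S(=O)(=O)OO
Why: Shi asymmetric epoxidation: the dioxirane formed from the D-fructose-derived ketone transfers oxygen to the trisubstituted olefin through a spiro transition state, which for this substitution pattern should give the (R)-configured epoxide carbon, the ester and the silyl ether being inert to Oxone at pH about 10.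

Step 4
Reactants: 5 methyl 3-{[(2R)-3,3-dimethyloxiran-2-yl]methyl}-4-[(triisopropylsilyl)oxy]benzoate
Product: 7 methyl (2S)-2-(2-hydroxypropan-2-yl)-2,3-dihydro-1-benzofuran-5-carboxylate, via epoxy phenol 6 (not isolated)
Conditions: TBAF, THF, 0 °C to 40 °C; aq. work-up
Reagents that add atoms: none
Why: Fluoride desilylation sets free the phenoxide, which opens the epoxide at its less hindered secondary carbon in a 5-exo-tet intramolecular SN2 reaction with inversion, so the (R)-epoxide carbon becomes the (S)-configured C2 of the dihydrobenzofuran and the former epoxide oxygen ends as the tertiary alcohol.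

Step 5
Reactants: 7 methyl (2S)-2-(2-hydroxypropan-2-yl)-2,3-dihydro-1-benzofuran-5-carboxylate
Product: 8 methyl (2S)-2-{2-[(triethylsilyl)oxy]propan-2-yl}-2,3-dihydro-1-benzofuran-5-carboxylate
Conditions: TESOTf, 2,6-lutidine, CH2Cl2, 0 °C
Reagents that add atoms: triethylsilyl trifluoromethanesulfonate (TESOTf), SMILES CC[Si](CC)(CC)OS(=O)(=O)C(F)(F)F
Why: Silylation of a hindered tertiary alcohol with a silyl triflate and a non-nucleophilic pyridine base; the triethylsilyl ether keeps the alcohol away from the strong bases and from Tf2O used later and is still removable by fluoride at the end.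

Step 6
Reactants: 8 methyl (2S)-2-{2-[(triethylsilyl)oxy]propan-2-yl}-2,3-dihydro-1-benzofuran-5-carboxylate
Product: 9 [(2S)-2-{2-[(triethylsilyl)oxy]propan-2-yl}-2,3-dihydro-1-benzofuran-5-yl]methanol
Conditions: i-Bu2AlH (DIBAL-H), CH2Cl2, −78 to 0 °C; aq. KNaC4H4O6 (Rochelle salt)
Reagents that add atoms: none
Why: Hydride reduction of the aryl ester to the benzylic alcohol with i-Bu2AlH, which leaves the silyl ether and the cyclic aryl ether untouched.

Step 7
Reactants: 9 [(2S)-2-{2-[(triethylsilyl)oxy]propan-2-yl}-2,3-dihydro-1-benzofuran-5-yl]methanol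
Product: 10 (2S)-5-(bromomethyl)-2-{2-[(triethylsilyl)oxy]propan-2-yl}-2,3-dihydro-1-benzofuran
Conditions: CBr4, PPh3, CH2Cl2, 0 °C; used directly after filtration through a short silica pad
Reagents that add atoms: carbon tetrabromide, SMILES BrC(Br)(Br)Br
Why: Appel reaction: the alkoxyphosphonium salt of the primary benzylic alcohol is displaced by bromide under neutral conditions that the acid-sensitive silyl ether should tolerate.

Step 8
Reactants: 11 dimethyl 2-hydroxymalonate (dimethyl tartronate); 12 (benzyloxy)acetyl chloride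
Product: 13 dimethyl 2-{[(benzyloxy)acetyl]oxy}malonate
Conditions: pyridine, CH2Cl2, 0 °C to rt
Reagents that add atoms: none
Why: Esterification of the secondary alcohol with an acid chloride (pyridine as acid scavenger); pyridine is too weak to enolise the tartronate C–H, so only O-acylation is expected.

Step 9
Reactants: 13 dimethyl 2-{[(benzyloxy)acetyl]oxy}malonate; 10 (2S)-5-(bromomethyl)-2-{2-[(triethylsilyl)oxy]propan-2-yl}-2,3-dihydro-1-benzofuran
Product: 14 dimethyl 2-{[(benzyloxy)acetyl]oxy}-2-{[(2S)-2-{2-[(triethylsilyl)oxy]propan-2-yl}-2,3-dihydro-1-benzofuran-5-yl]methyl}malonate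
Conditions: NaH (0.95 equiv relative to 13), THF/DMF, 0 °C; then 10, 0 °C to rt
Reagents that add atoms: none
Why: Malonic ester alkylation: NaH removes the doubly activated C–H of the 2-acyloxymalonate and the enolate displaces the reactive benzylic bromide (SN2) to build the quaternary carbon, while keeping NaH below one equivalent leaves no base strong enough to enolise the benzyloxyacetate and start an uncontrolled cyclisation.

Step 10
Reactants: 14 dimethyl 2-{[(benzyloxy)acetyl]oxy}-2-{[(2S)-2-{2-[(triethylsilyl)oxy]propan-2-yl}-2,3-dihydro-1-benzofuran-5-yl]methyl}malonate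
Product: 15 methyl (2S)-4-(benzyloxy)-3-hydroxy-5-oxo-2-{[(2S)-2-{2-[(triethylsilyl)oxy]propan-2-yl}-2,3-dihydro-1-benzofuran-5-yl]methyl}-2,5-dihydrofuran-2-carboxylate
Conditions: C2-symmetric bis(1-phenylethyl)amine hydrochloride (2.2 equiv, enantiomer giving (S) at C5), n-BuLi (4.4 equiv), THF, −78 to 0 °C, then −78 °C; 14 added slowly, −78 to −40 °C; AcOH quench, cold dilute aq. HCl wash
Reagents that add atoms: none
Why: Proposed new method: the lithium amide removes a proton from the only enolisable position, the benzyloxyacetate CH2, giving a chelated lithium enolate that stays bound in a mixed aggregate with the excess chiral amide and LiCl; its carbon adds to one of the two methyl ester carbonyls on the quaternary carbon, methoxide leaves, and the resulting 3-benzyloxyfuran-2,4-dione is deprotonated at once to the lithium tetronate, which makes the closure irreversible. The closest known reactions are the lithium-amide-induced Claisen (Dieckmann) cyclisation of α-(alkoxyacetoxy) esters to 3-alkoxytetronic acids, enantioselective C–C bond formations of lithium enolates held in mixed aggregates with chiral lithium amides, and catalytic desymmetrisations of prochiral 2,2-disubstituted malonates. The lactone ring closes in the 5-exo-trig mode, the enolate carbon (C3) attacking the ester carbonyl that becomes C4. The new stereocenter C5 arises solely from the choice between the two diastereotopic CO2Me groups and is controlled by the chiral amide, which in the compact lithium-bridged bicyclic transition state should force the arylmethyl group and the spectator ester into different positions; the distant dihydrobenzofuran center gives no useful bias of its own. The step needs ester-group selectivity and site-selective enolisation, and the substrate secures the latter because the tartronate carbon and the methyl esters carry no α-hydrogen, the two esters are identical so that methoxide exchange is degenerate, and the fully substituted C5 speeds ring closure (gem-disubstitution) and cannot epimerise once set.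

Step 11
Reactants: 15 methyl (2S)-4-(benzyloxy)-3-hydroxy-5-oxo-2-{[(2S)-2-{2-[(triethylsilyl)oxy]propan-2-yl}-2,3-dihydro-1-benzofuran-5-yl]methyl}-2,5-dihydrofuran-2-carboxylate
Product: 16 methyl (2S)-4-(benzyloxy)-5-oxo-2-{[(2S)-2-{2-[(triethylsilyl)oxy]propan-2-yl}-2,3-dihydro-1-benzofuran-5-yl]methyl}-3-{[(trifluoromethyl)sulfonyl]oxy}-2,5-dihydrofuran-2-carboxylate
Conditions: Tf2O, i-Pr2NEt, CH2Cl2, −78 °C
Reagents that add atoms: trifluoromethanesulfonic anhydride (Tf2O), SMILES O=S(=O)(OS(=O)(=O)C(F)(F)F)C(F)(F)F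
Why: O-Sulfonylation of the tetronic acid: the tetronate reacts with Tf2O at the C4 oxygen, the only free hydroxyl, to give the vinylogous acyl triflate needed for cross-coupling, with C5 untouched because it bears no hydrogen.

Step 12
Reactants: 16 methyl (2S)-4-(benzyloxy)-5-oxo-2-{[(2S)-2-{2-[(triethylsilyl)oxy]propan-2-yl}-2,3-dihydro-1-benzofuran-5-yl]methyl}-3-{[(trifluoromethyl)sulfonyl]oxy}-2,5-dihydrofuran-2-carboxylate; 17 [4-(benzyloxy)phenyl]boronic acid
Product: 18 methyl (2S)-4-(benzyloxy)-3-[4-(benzyloxy)phenyl]-5-oxo-2-{[(2S)-2-{2-[(triethylsilyl)oxy]propan-2-yl}-2,3-dihydro-1-benzofuran-5-yl]methyl}-2,5-dihydrofuran-2-carboxylate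
Conditions: Pd(OAc)2 (5 mol%), SPhos (10 mol%), K3PO4, toluene/H2O (10:1), 60 °C
Reagents that add atoms: none
Why: Suzuki–Miyaura coupling: oxidative addition of zerovalent palladium into the electron-poor C4–OTf bond, transmetalation from the boronate and reductive elimination form the C4–aryl bond, the bulky electron-rich biarylphosphine helping at the hindered position next to the quaternary carbon.

Step 13
Reactants: 18 methyl (2S)-4-(benzyloxy)-3-[4-(benzyloxy)phenyl]-5-oxo-2-{[(2S)-2-{2-[(triethylsilyl)oxy]propan-2-yl}-2,3-dihydro-1-benzofuran-5-yl]methyl}-2,5-dihydrofuran-2-carboxylate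
Product: 19 methyl (2S)-4-(benzyloxy)-3-[4-(benzyloxy)phenyl]-2-{[(2S)-2-(2-hydroxypropan-2-yl)-2,3-dihydro-1-benzofuran-5-yl]methyl}-5-oxo-2,5-dihydrofuran-2-carboxylate
Conditions: HF·pyridine, pyridine, THF, 0 °C to rt
Reagents that add atoms: none
Why: Fluoride-mediated desilylation with pyridine-buffered HF should remove the triethylsilyl ether without opening the lactone, cleaving the methyl ester or touching the benzyl ethers.

Step 14
Reactants: 19 methyl (2S)-4-(benzyloxy)-3-[4-(benzyloxy)phenyl]-2-{[(2S)-2-(2-hydroxypropan-2-yl)-2,3-dihydro-1-benzofuran-5-yl]methyl}-5-oxo-2,5-dihydrofuran-2-carboxylate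
Product: 20 methyl (2S)-4-hydroxy-3-(4-hydroxyphenyl)-2-{[(2S)-2-(2-hydroxypropan-2-yl)-2,3-dihydro-1-benzofuran-5-yl]methyl}-5-oxo-2,5-dihydrofuran-2-carboxylate
Conditions: H2 (1 atm), 10% Pd/C, EtOAc, rt
Reagents that add atoms: none
Why: Catalytic hydrogenolysis cleaves the enol benzyl ether and the aryl benzyl ether in one operation, while the tetrasubstituted conjugated C3=C4 double bond and the hindered C5–O bond should resist reduction under one atmosphere of H2.

**Compound list**

1 | methyl 4-hydroxybenzoate | COC(=O)c1ccc(O)cc1 | starting material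
2 | 1-bromo-3-methylbut-2-ene (prenyl bromide) | CC(C)=CCBr | starting material
3 | methyl 4-hydroxy-3-(3-methylbut-2-en-1-yl)benzoate | COC(=O)c1ccc(O)c(CC=C(C)C)c1 | intermediate
4 | methyl 3-(3-methylbut-2-en-1-yl)-4-[(triisopropylsilyl)oxy]benzoate | COC(=O)c1ccc(O[Si](C(C)C)(C(C)C)C(C)C)c(CC=C(C)C)c1 | intermediate
5 | methyl 3-{[(2R)-3,3-dimethyloxiran-2-yl]methyl}-4-[(triisopropylsilyl)oxy]benzoate | COC(=O)c1ccc(O[Si](C(C)C)(C(C)C)C(C)C)c(C[C@H]2OC2(C)C)c1 | intermediate
6 | methyl 3-{[(2R)-3,3-dimethyloxiran-2-yl]methyl}-4-hydroxybenzoate (formed as its tetrabutylammonium phenoxide, not isolated) | COC(=O)c1ccc(O)c(C[C@H]2OC2(C)C)c1 | intermediate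
7 | methyl (2S)-2-(2-hydroxypropan-2-yl)-2,3-dihydro-1-benzofuran-5-carboxylate | COC(=O)c1ccc2c(c1)C[C@@H](C(C)(C)O)O2 | intermediate
8 | methyl (2S)-2-{2-[(triethylsilyl)oxy]propan-2-yl}-2,3-dihydro-1-benzofuran-5-carboxylate | COC(=O)c1ccc2c(c1)C[C@@H](C(C)(C)O[Si](CC)(CC)CC)O2 | intermediate
9 | [(2S)-2-{2-[(triethylsilyl)oxy]propan-2-yl}-2,3-dihydro-1-benzofuran-5-yl]methanol | OCc1ccc2c(c1)C[C@@H](C(C)(C)O[Si](CC)(CC)CC)O2 | intermediate
10 | (2S)-5-(bromomethyl)-2-{2-[(triethylsilyl)oxy]propan-2-yl}-2,3-dihydro-1-benzofuran | BrCc1ccc2c(c1)C[C@@H](C(C)(C)O[Si](CC)(CC)CC)O2 | intermediate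
11 | dimethyl 2-hydroxymalonate (dimethyl tartronate) | COC(=O)C(O)C(=O)OC | starting material
12 | (benzyloxy)acetyl chloride | O=C(Cl)COCc1ccccc1 | starting material
13 | dimethyl 2-{[(benzyloxy)acetyl]oxy}malonate | COC(=O)C(OC(=O)COCc1ccccc1)C(=O)OC | intermediate
14 | dimethyl 2-{[(benzyloxy)acetyl]oxy}-2-{[(2S)-2-{2-[(triethylsilyl)oxy]propan-2-yl}-2,3-dihydro-1-benzofuran-5-yl]methyl}malonate | COC(=O)C(Cc1ccc2c(c1)C[C@@H](C(C)(C)O[Si](CC)(CC)CC)O2)(OC(=O)COCc1ccccc1)C(=O)OC | intermediate
15 | methyl (2S)-4-(benzyloxy)-3-hydroxy-5-oxo-2-{[(2S)-2-{2-[(triethylsilyl)oxy]propan-2-yl}-2,3-dihydro-1-benzofuran-5-yl]methyl}-2,5-dihydrofuran-2-carboxylate | COC(=O)[C@@]1(Cc2ccc3c(c2)C[C@@H](C(C)(C)O[Si](CC)(CC)CC)O3)OC(=O)C(OCc2ccccc2)=C1O | intermediate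
16 | methyl (2S)-4-(benzyloxy)-5-oxo-2-{[(2S)-2-{2-[(triethylsilyl)oxy]propan-2-yl}-2,3-dihydro-1-benzofuran-5-yl]methyl}-3-{[(trifluoromethyl)sulfonyl]oxy}-2,5-dihydrofuran-2-carboxylate | COC(=O)[C@@]1(Cc2ccc3c(c2)C[C@@H](C(C)(C)O[Si](CC)(CC)CC)O3)OC(=O)C(OCc2ccccc2)=C1OS(=O)(=O)C(F)(F)F | intermediate
17 | [4-(benzyloxy)phenyl]boronic acid | OB(O)c1ccc(OCc2ccccc2)cc1 | starting material
18 | methyl (2S)-4-(benzyloxy)-3-[4-(benzyloxy)phenyl]-5-oxo-2-{[(2S)-2-{2-[(triethylsilyl)oxy]propan-2-yl}-2,3-dihydro-1-benzofuran-5-yl]methyl}-2,5-dihydrofuran-2-carboxylate | COC(=O)[C@@]1(Cc2ccc3c(c2)C[C@@H](C(C)(C)O[Si](CC)(CC)CC)O3)OC(=O)C(OCc2ccccc2)=C1c1ccc(OCc2ccccc2)cc1 | intermediate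
19 | methyl (2S)-4-(benzyloxy)-3-[4-(benzyloxy)phenyl]-2-{[(2S)-2-(2-hydroxypropan-2-yl)-2,3-dihydro-1-benzofuran-5-yl]methyl}-5-oxo-2,5-dihydrofuran-2-carboxylate | COC(=O)[C@@]1(Cc2ccc3c(c2)C[C@@H](C(C)(C)O)O3)OC(=O)C(OCc2ccccc2)=C1c1ccc(OCc2ccccc2)cc1 | intermediate
20 | methyl (2S)-4-hydroxy-3-(4-hydroxyphenyl)-2-{[(2S)-2-(2-hydroxypropan-2-yl)-2,3-dihydro-1-benzofuran-5-yl]methyl}-5-oxo-2,5-dihydrofuran-2-carboxylate | COC(=O)[C@@]1(Cc2ccc3c(c2)C[C@@H](C(C)(C)O)O3)OC(=O)C(O)=C1c1ccc(O)cc1 | target

**Totals and risks**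

Total step count: 14. Longest linear sequence: 13 steps (steps 1–7 and 9–14, from methyl 4-hydroxybenzoate); step 8 is a one-step side branch.

Most likely to fail, first: step 10. The chiral amide aggregate may discriminate poorly between the two methyl ester groups, or the ester enolate may lose ketene before ring closure. The fallback uses known chemistry and sets out from 14. Cyclisation with LiN(SiMe3)2 in THF at −78 °C, the established achiral Claisen closure of alkoxyacetoxy esters, should give 15 together with its C5 epimer, methyl (2R)-4-(benzyloxy)-3-hydroxy-5-oxo-2-{[(2S)-2-{2-[(triethylsilyl)oxy]propan-2-yl}-2,3-dihydro-1-benzofuran-5-yl]methyl}-2,5-dihydrofuran-2-carboxylate F1. The mixture is triflated as in step 11 to 16 and the epimeric triflate, methyl (2R)-4-(benzyloxy)-5-oxo-2-{[(2S)-2-{2-[(triethylsilyl)oxy]propan-2-yl}-2,3-dihydro-1-benzofuran-5-yl]methyl}-3-{[(trifluoromethyl)sulfonyl]oxy}-2,5-dihydrofuran-2-carboxylate F2. These are diastereomers because of the fixed dihydrobenzofuran center and are separated by preparative chromatography, on a chiral stationary phase if silica gel does not resolve them. The route is rejoined at 16.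

Second: step 12. The aqueous base may cleave the vinylogous acyl triflate back to the tetronate, and transmetalation at C4, flanked by the quaternary C5 and the benzyloxy-bearing C3, may be slow enough for protodeboronation to compete. The fallback sets out from 16 and is a base-free, anhydrous Negishi coupling with [4-(benzyloxy)phenyl]zinc iodide F3, prepared from 1-(benzyloxy)-4-iodobenzene with zinc dust and LiCl in THF and coupled with Pd(PPh3)4 in THF at rt to 50 °C. It comes back to the route at 18.

Third: step 1. O-Prenylation and double alkylation may compete with ortho C-alkylation of the phenoxide. The fallback sets out from 1 and returns at 3: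
- O-alkylation with 3-chloro-3-methylbut-1-yne (DBU, CuCl2 cat., MeCN, 0 °C) gives methyl 4-[(2-methylbut-3-yn-2-yl)oxy]benzoate F4.
- Semihydrogenation over Pd/CaCO3 poisoned with Pb(OAc)2 (quinoline, H2, EtOAc) gives methyl 4-[(2-methylbut-3-en-2-yl)oxy]benzoate F5.
- Aromatic Claisen rearrangement (N,N-diethylaniline, about 130 °C) moves the allyl unit to the ortho carbon with allylic transposition and gives 3.

**Further compounds**

F1 | step 10 | methyl (2R)-4-(benzyloxy)-3-hydroxy-5-oxo-2-{[(2S)-2-{2-[(triethylsilyl)oxy]propan-2-yl}-2,3-dihydro-1-benzofuran-5-yl]methyl}-2,5-dihydrofuran-2-carboxylate | COC(=O)[C@]1(Cc2ccc3c(c2)C[C@@H](C(C)(C)O[Si](CC)(CC)CC)O3)OC(=O)C(OCc2ccccc2)=C1O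
F2 | step 10 | methyl (2R)-4-(benzyloxy)-5-oxo-2-{[(2S)-2-{2-[(triethylsilyl)oxy]propan-2-yl}-2,3-dihydro-1-benzofuran-5-yl]methyl}-3-{[(trifluoromethyl)sulfonyl]oxy}-2,5-dihydrofuran-2-carboxylate | COC(=O)[C@]1(Cc2ccc3c(c2)C[C@@H](C(C)(C)O[Si](CC)(CC)CC)O3)OC(=O)C(OCc2ccccc2)=C1OS(=O)(=O)C(F)(F)F
F3 | step 12 | [4-(benzyloxy)phenyl]zinc iodide | I[Zn]c1ccc(OCc2ccccc2)cc1
F4 | step 1 | methyl 4-[(2-methylbut-3-yn-2-yl)oxy]benzoate | COC(=O)c1ccc(OC(C)(C)C#C)cc1
F5 | step 1 | methyl 4-[(2-methylbut-3-en-2-yl)oxy]benzoate | COC(=O)c1ccc(OC(C)(C)C=C)cc1
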